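The readings are calculated with made-up constants; scatter was added.

If each substrate that reacts takes up one second reagent, by whatever route, then the recipe leaves a small reserve: the margin, the second reagent charged beyond one for one, 0.00310 M. That is 4.76 % of its own charge. Substrate is then the limiting reagent, a finished flask holds just the margin, and any second reagent above it marks substrate not yet through to its end.

| setting | larch | ash | birch | autumn | midnight | noon |
|---|---|---|---|---|---|---|
| substrate | 0.062 M | 0.062 M | 0.062 M | 0.062 M | 0.062 M (fed, over 3.0 h) | 0.062 M |
| second reagent | 0.0651 M | 0.033 M | 0.049 M | 0.0651 M | 0.0651 M | 0.0651 M (fed, over 3.0 h) |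
| gas | 18 mM (held) | 18 mM (held) | 18 mM (held) | 18 mM (held) | 18 mM (held) | 18 mM (held) |
| remark | run made earlier | run made earlier | run made earlier | everything together at the start | all else is in the flask from the start; the feed brings no volume worth counting | all else is in the flask from the start; the feed brings no volume worth counting |
| time |  |  |  | 8.0 h | 8.0 h | 8.0 h |

| run | time / h | target / % |
|---|---|---|
| larch | 0.417 | 0 |
| larch | 1.33 | 4.3 |
| larch | 2.00 | 6.6 |
| larch | 3.00 | 9.2 |
| larch | 5.00 | 12.7 |
| ash | 0.667 | 0 |
| ash | 1.33 | 0.8 |
| ash | 2.50 | 3.3 |
| ash | 4.00 | 4.0 |
| ash | 8.00 | 3.6 |
| birch | 0.667 | 1.1 |
| birch | 2.00 | 4.3 |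
| birch | 4.00 | 8.5 |
| birch | 6.00 | 9.6 |
| birch | 8.00 | 10.3 |

(each reading ± 1 percentage point)

- the flask that comes out highest in amount of target, in percent of the substrate charged, or "all alike" when all lie within 1.5 percentage points (autumn / midnight / noon / all alike)
- target at the end, in percent of the substrate charged, autumn
- target at the end, in percent of the substrate charged, midnight
- target at the end, in percent of the substrate charged, noon

- the numbers in the tables scatter with a standard deviation of 1 percentage point
- at the start none of the gas is in solution

The objection is that target may cost two second reagents. With all substrate reacted, target could then reach 5.00 % of the substrate, yet the larch run, the same recipe as autumn, reads 12.7 % at 5.00 h, which is higher by 7.7 percentage points against a scatter of 1 point. No reading shows the substrate, though, so this weakens the objection without removing it.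

The sign of the margin offers a second test. The ash run has a deficit of 0.0290 M, so its second reagent should give out and its target stop, and it reads 4.0 % at 4.00 h and 3.6 % at 8.00 h. The larch run, with a positive margin, still gains 3.5 points between 3.00 h and 5.00 h. The reckoning made here therefore commits to a rule, not to target figures: autumn, midnight and noon share one margin, and what stands above it at the end is target or side product still to come.

The forecast puts midnight highest, with autumn at 16 %, midnight at 20 % and noon at 12 %. It pictures a two-step path “with target needing a second” second reagent.

The flasks give autumn 14.9 %, midnight 27.8 % and noon 39.3 %, so noon comes highest, the flask the forecast put lowest.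

    substrate + partner → intermediate (k = 92.8 /M/h)
    second reagent + intermediate → target (k = 21.3 /M/h)
    substrate + second reagent → side product (k = 48.6 /M/h)
    gas ⇌ partner, rate k4*(csat - [partner]) (kL = 0.999 /h)

Autumn has not come to rest at 8.00 h. Its second reagent stands at 9.5 % of the charge, and the part above the margin equals 4.99 % of the substrate, beside 4.99 % of intermediate. At 80.0 h autumn's second reagent is down to 4.78 % of its charge, beside the margin's 4.76 %, and its target has risen from 14.9 % to 19.9 %. Noon holds 12 % of its second reagent at 8.00 h, which above the margin equals 8.00 % of the substrate, and its target goes from 39.3 % to 47.3 % at 80.0 h.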